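Cuts, in retrosynthetic order: the three ArO–CH2Ph bonds, the C8–CH2 bond between ring A of the flavonol and the p-hydroxybenzyl group, the C3–OH bond, O1–C2 of ring C, and the Cα=Cβ bond of a chalcone.
Forward: ring A (di-O-benzylated phloroacetophenone) and ring B (4-benzyloxybenzaldehyde) are joined to a chalcone, ring C is closed oxidatively at O1–C2, and C3 is hydroxylated. The finished flavonol is then joined through its C8–H to 4-hydroxybenzyl alcohol, and one hydrogenolysis ends the route.
Enabling feature: the CH2 stands para to the phenolic OH of its ring, so the alcohol loses water to a p-quinone methide. C8 of ring A is a phloroglucinol-type CH (ortho to O7 and O1, para to O5) that adds to it, both rings regain aromaticity, and no halogen or metal handle is needed.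
Regiocontrol (C8, not C6): the peri C4=O holds the 5-O-benzyl group over C6. The benzyl ethers are the only helpers and leave together in the last step.
Stereochemistry: the target has no stereogenic element. The E-alkene of the chalcone and the racemic centres of the transient flavanone and epoxide vanish on the way.
Key step: step 5

Assumption: the target SMILES holds no stereocentre, stereogenic double bond or axis. "Single enantiomer" is therefore read as the one achiral constitution given, and the selectivity problem is regiochemical (C8 versus C6).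

Step 1
Reactants: 1 2,4,6-trihydroxyacetophenone
Product: 2 1-[2,4-bis(benzyloxy)-6-hydroxyphenyl]ethan-1-one
Conditions: BnBr (2.1 equiv), K2CO3 (2.2 equiv), DMF, 0 °C → rt
Reagents that add atoms: benzyl bromide BrCc1ccccc1
Why: Williamson etherification of the 4-OH and of one of the two equivalent ortho OH groups, which should stop at the diether because the last OH is tied up in a strong hydrogen bond to the acetyl C=O and is the least acidic and least nucleophilic one.

Step 2
Reactants: 2 1-[2,4-bis(benzyloxy)-6-hydroxyphenyl]ethan-1-one; 3 4-(benzyloxy)benzaldehyde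
Product: 4 (E)-1-[2,4-bis(benzyloxy)-6-hydroxyphenyl]-3-[4-(benzyloxy)phenyl]prop-2-en-1-one
Conditions: KOH (50 % aq.), EtOH/THF, rt, 24 h
Reagents that add atoms: none
Why: Claisen–Schmidt condensation of the methyl ketone enolate with a non-enolisable aldehyde, in which E1cB loss of water gives the conjugated E-enone, whose geometry has no consequence later.

Step 3
Reactants: 4 (E)-1-[2,4-bis(benzyloxy)-6-hydroxyphenyl]-3-[4-(benzyloxy)phenyl]prop-2-en-1-one
Product: 6 5,7-bis(benzyloxy)-2-[4-(benzyloxy)phenyl]-4H-chromen-4-one, via tri-O-benzyl flavanone 5 (not isolated)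
Conditions: I2 (10 mol %), DMSO, 130 °C, 2 h
Reagents that add atoms: none
Why: Iodine-catalysed oxidative cyclisation of a 2'-hydroxychalcone, in which 6-endo oxa-Michael addition of the free phenol oxygen to Cβ closes ring C to flavanone 5 and the I2/DMSO couple dehydrogenates C2–C3, with DMSO as the terminal oxidant.

Step 4
Reactants: 6 5,7-bis(benzyloxy)-2-[4-(benzyloxy)phenyl]-4H-chromen-4-one
Product: 8 5,7-bis(benzyloxy)-2-[4-(benzyloxy)phenyl]-3-hydroxy-4H-chromen-4-one (5,7,4'-tri-O-benzylkaempferol), via flavone 2,3-epoxide 7 (not isolated)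
Conditions: DMDO (acetone solution, 2 equiv), CH2Cl2, 0 °C; then TsOH·H2O (10 mol %), CH2Cl2, rt
Reagents that add atoms: dimethyldioxirane CC1(C)OO1
Why: Epoxidation of the enol-ether-like C2=C3 bond with neutral DMDO, acid-catalysed opening at C2 (cation stabilised by O1 and the 4-alkoxyphenyl ring) and loss of H3 make up the established flavone-to-flavonol oxidation, which aryl benzyl ethers tolerate and in which the two racemic centres of 7 disappear.

Step 5
Reactants: 8 5,7,4'-tri-O-benzylkaempferol; 9 4-hydroxybenzyl alcohol
Product: 11 5,7-bis(benzyloxy)-2-[4-(benzyloxy)phenyl]-3-hydroxy-8-(4-hydroxybenzyl)-4H-chromen-4-one, via p-quinone methide 10 (not isolated)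
Conditions: TsOH·H2O (5 mol %), HFIP/CH2Cl2 1:1, 30 °C, Ar; 9 (1.0 equiv, in HFIP) added over 4 h to 8 (1.2 equiv)
Reagents that add atoms: none
Why: Catalytic acid in the strongly ionising but poorly nucleophilic HFIP dehydrates 9 to p-quinone methide 10 (in equilibrium with its O-protonated form, the 4-hydroxybenzyl cation), C8 of ring A of 8 adds to the exocyclic CH2 in the 1,6-sense, and loss of H8 makes both six-membered rings aromatic again, with water as the only by-product. The closest known reaction types are the acid-catalysed Friedel–Crafts 1,6-addition of electron-rich arenes to p-quinone methides made in situ from 4-hydroxybenzyl alcohols and the C-hydroxybenzylation of acylphloroglucinol and flavonoid A rings with hydroxybenzyl alcohols. No ring is closed and no stereocentre is formed. The step needs C8 over C6: both carbons are activated by three oxygens, but the peri C4=O forces the CH2Ph of the 5-ether to point toward C6, so that C6 is walled in by two benzyloxy groups, whereas C8 is flanked by the tied-back ring oxygen O1 and by a 7-ether that can turn away, which is also why 5,7-di-O-alkylflavones are halogenated at C8 and 5,7-di-O-benzylflavans capture benzylic cations there. It also needs C- over O-attack and one benzylation only: adducts of 10 with the 3-OH, the C4=O, the phenol OH of 9 or 11, or HFIP are 4-hydroxybenzyl O-derivatives that revert to 10 under the same conditions, so that material should drain into the irreversible C–C bond, ring B is deactivated by its conjugation with C2=C3–C4=O, and slow addition of 9 to a slight excess of 8 keeps self-condensation of 10 and attack on 11 low. The plain benzyl aryl ethers could ionise only to the far less stabilised PhCH2+ and should therefore survive catalytic acid at 30 °C.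

Step 6
Reactants: 11 5,7-bis(benzyloxy)-2-[4-(benzyloxy)phenyl]-3-hydroxy-8-(4-hydroxybenzyl)-4H-chromen-4-one
Product: 12 8-C-p-hydroxybenzylkaempferol
Conditions: H2 (1 atm), 10 % Pd/C, THF/MeOH 1:1, rt
Reagents that add atoms: none
Why: Catalytic hydrogenolysis cleaves the three ArO–CH2Ph bonds under neutral conditions, while the diarylmethane C8–CH2 bond (no heteroatom leaving group) and the conjugated C2=C3 of the flavonol should stay intact at 1 atm, and the absence of hot acid avoids opening and reclosure of ring C that would move the benzyl group from C8 to C6.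

Compound list
1 | 2,4,6-trihydroxyacetophenone (phloroacetophenone) | CC(=O)c1c(O)cc(O)cc1O | starting material
2 | 1-[2,4-bis(benzyloxy)-6-hydroxyphenyl]ethan-1-one | CC(=O)c1c(O)cc(OCc2ccccc2)cc1OCc1ccccc1 | intermediate
3 | 4-(benzyloxy)benzaldehyde | O=Cc1ccc(OCc2ccccc2)cc1 | starting material
4 | (E)-1-[2,4-bis(benzyloxy)-6-hydroxyphenyl]-3-[4-(benzyloxy)phenyl]prop-2-en-1-one (chalcone) | O=C(/C=C/c1ccc(OCc2ccccc2)cc1)c1c(O)cc(OCc2ccccc2)cc1OCc1ccccc1 | intermediate
5 | 5,7-bis(benzyloxy)-2-[4-(benzyloxy)phenyl]chroman-4-one (flavanone, racemic, not isolated) | O=C1CC(c2ccc(OCc3ccccc3)cc2)Oc2cc(OCc3ccccc3)cc(OCc3ccccc3)c21 | intermediate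
6 | 5,7-bis(benzyloxy)-2-[4-(benzyloxy)phenyl]-4H-chromen-4-one (tri-O-benzylapigenin) | O=c1cc(-c2ccc(OCc3ccccc3)cc2)oc2cc(OCc3ccccc3)cc(OCc3ccccc3)c12 | intermediate
7 | 2,3-epoxide of 6 (racemic, ring fusion necessarily cis, not isolated) | O=C1C2OC2(c2ccc(OCc3ccccc3)cc2)Oc2cc(OCc3ccccc3)cc(OCc3ccccc3)c21 | intermediate
8 | 5,7-bis(benzyloxy)-2-[4-(benzyloxy)phenyl]-3-hydroxy-4H-chromen-4-one (5,7,4'-tri-O-benzylkaempferol) | O=c1c(O)c(-c2ccc(OCc3ccccc3)cc2)oc2cc(OCc3ccccc3)cc(OCc3ccccc3)c12 | intermediate
9 | 4-hydroxybenzyl alcohol | OCc1ccc(O)cc1 | starting material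
10 | p-quinone methide (4-methylidenecyclohexa-2,5-dien-1-one, not isolated) | C=C1C=CC(=O)C=C1 | intermediate
11 | 5,7-bis(benzyloxy)-2-[4-(benzyloxy)phenyl]-3-hydroxy-8-(4-hydroxybenzyl)-4H-chromen-4-one | O=c1c(O)c(-c2ccc(OCc3ccccc3)cc2)oc2c(Cc3ccc(O)cc3)c(OCc3ccccc3)cc(OCc3ccccc3)c12 | intermediate
12 | 8-C-p-hydroxybenzylkaempferol (achiral) | O=c1c(O)c(-c2ccc(O)cc2)oc2c(Cc3ccc(O)cc3)c(O)cc(O)c12 | target

Total step count: 6. Longest linear sequence: 6 (1 → 12).

Steps most likely to fail

Step 5. Three things may go wrong. Hydrogen bonding or protonation at C4=O may lower the nucleophilicity of ring A so far that the quinone methide condenses with itself. Early loss of the 5-O-benzyl group may open C6 to attack. A second benzylation may follow the first. The fallback fixes the site with a halogen and forms the same bond by cross-coupling; it sets out from 8 and comes back at 12. Compound 8 would be O-benzylated at O3 (BnBr, K2CO3, DMF) to 3,5,7,4'-tetra-O-benzylkaempferol F1. This would be iodinated with NIS/TFA in MeCN, at the position known for 5,7-di-O-alkylflavones, to 8-iodo-3,5,7,4'-tetra-O-benzylkaempferol F2. A Negishi coupling (Pd(OAc)2, SPhos, THF, 40 °C) would then join F2 with 4-(benzyloxy)benzylzinc chloride F3, made from commercial 4-(benzyloxy)benzyl chloride with Zn dust and LiCl in THF. The product would be 8-[4-(benzyloxy)benzyl]-3,5,7,4'-tetra-O-benzylkaempferol F4. Hydrogenolysis under the conditions of step 6 then removes all five benzyl groups and gives 12.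

Step 4. Epoxidation of the enone-type C2=C3 bond may be slow, so that conversion stays incomplete while excess oxidant begins to attack the benzylic C–H bonds of the ethers. The fallback replaces alkene oxidation by deprotonation, borylation and oxidation; it sets out from 6 and comes back at 8. Compound 6 would be deprotonated at C3 with LDA (THF, −78 °C) to the 3-lithioflavone F5. Trapping with B(OMe)3 and acidification with AcOH would give the dimethyl flavone-3-boronate F6. Oxidation in the same flask with H2O2 gives 8.

Step 3. Hydrogen iodide formed at 130 °C may strip the acid-labile peri 5-O-benzyl group, which would remove the shield that step 5 relies on. The fallback builds ring C by acyl transfer instead of chalcone oxidation; it sets out from 2, bypasses 4 and comes back at 6. Compound 2 would be O-acylated with commercial 4-(benzyloxy)benzoyl chloride (pyridine, DMAP cat.) to 2-acetyl-3,5-bis(benzyloxy)phenyl 4-(benzyloxy)benzoate F7. A Baker–Venkataraman rearrangement (KOH, pyridine, 50 °C) would give 1-[2,4-bis(benzyloxy)-6-hydroxyphenyl]-3-[4-(benzyloxy)phenyl]propane-1,3-dione F8. Cyclodehydration with catalytic TsOH in toluene at 80 °C gives 6.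

Further compounds
F1 | step 5 | 3,5,7,4'-tetra-O-benzylkaempferol | O=c1c(OCc2ccccc2)c(-c2ccc(OCc3ccccc3)cc2)oc2cc(OCc3ccccc3)cc(OCc3ccccc3)c12
F2 | step 5 | 8-iodo-3,5,7,4'-tetra-O-benzylkaempferol | O=c1c(OCc2ccccc2)c(-c2ccc(OCc3ccccc3)cc2)oc2c(I)c(OCc3ccccc3)cc(OCc3ccccc3)c12
F3 | step 5 | 4-(benzyloxy)benzylzinc chloride | Cl[Zn]Cc1ccc(OCc2ccccc2)cc1
F4 | step 5 | 8-[4-(benzyloxy)benzyl]-3,5,7,4'-tetra-O-benzylkaempferol | O=c1c(OCc2ccccc2)c(-c2ccc(OCc3ccccc3)cc2)oc2c(Cc3ccc(OCc4ccccc4)cc3)c(OCc3ccccc3)cc(OCc3ccccc3)c12
F5 | step 4 | 3-lithioflavone (3-lithio derivative of 6) | [Li]c1c(-c2ccc(OCc3ccccc3)cc2)oc2cc(OCc3ccccc3)cc(OCc3ccccc3)c2c1=O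
F6 | step 4 | dimethyl flavone-3-boronate (3-(dimethoxyboryl) derivative of 6) | COB(OC)c1c(-c2ccc(OCc3ccccc3)cc2)oc2cc(OCc3ccccc3)cc(OCc3ccccc3)c2c1=O
F7 | step 3 | 2-acetyl-3,5-bis(benzyloxy)phenyl 4-(benzyloxy)benzoate | CC(=O)c1c(OC(=O)c2ccc(OCc3ccccc3)cc2)cc(OCc2ccccc2)cc1OCc1ccccc1
F8 | step 3 | 1-[2,4-bis(benzyloxy)-6-hydroxyphenyl]-3-[4-(benzyloxy)phenyl]propane-1,3-dione | O=C(CC(=O)c1ccc(OCc2ccccc2)cc1)c1c(O)cc(OCc2ccccc2)cc1OCc1ccccc1
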